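**Plan**

1. Numbering used throughout (germacrane): C1 = epoxide CH, C10 = epoxide carbon bearing the formyl carbon C14, C2/C3 = the ring CH2–CH2, C4(CH3)=C5, C6(OAc), C7(iPr), C8(OAc), C9H2.
2. Cuts: C1–O/C10–O (epoxide, from the allylic alcohol of the C1=C10 enal); then the ring bond C2–C3 by a retro-Cope that re-forms C5–C10, giving a cyclohexane with vinyl + CHO on C10 and isopropenyl on C5; then C1=C2 (Wittig), C10–C14 (orthoformate), C5–C4 (cuprate), C5=C10 (aldol condensation), C8–C9 (Grignard), C6–C7 (aldol).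
3. Enabling feature: C1=C10 (latent in the epoxide) and C4=C5 are 1,5-related through C2–C3, so the ten-membered ring is the Cope isomer of a 1,2-dialkenylcyclohexane (ring C5–C10). The formyl group on C10 is conjugated only in the ten-membered isomer, and the all-trans C6/C7/C8 triad is all-equatorial on that cyclohexane.
4. Forward order: acyclic chain with the triad → cyclohexenecarbaldehyde (first ring, aldol condensation) → quaternary C10 → cyclodecadienal (Cope ring expansion six to ten with in situ enal isomerisation) → epoxide ring last.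
5. Stereochemistry: C6 and C7 from the oxazolidinone syn-aldol, C8 from 1,3-syn reduction. C5 and C10 are temporary centres set by substrate control (isopropenyl trans to O–C6, vinyl cis to isopropenyl) and are translated into the 4Z alkene by the chair transition state. The enal geometry is thermodynamic, and C1/C10 come from D-(−)-diethyl tartrate.

Key step: step 13

Assumption: the target SMILES is read as (1R,10S,6S,7S,8R) with C4=C5 Z in the numbering above, i.e. C2 and C9 are cis on the epoxide and C3 and C6 are cis on the alkene.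

Remark: compound 3 can also be bought; step 1 is kept so that the route starts from undisputed catalogue compounds.

**Route**

Step 1
Reactants: 1 (R)-4-benzyloxazolidin-2-one; 2 3-methylbutanoyl chloride
Product: 3 (R)-4-benzyl-3-(3-methylbutanoyl)oxazolidin-2-one
Conditions: Et3N, DMAP (cat.), CH2Cl2, 0 °C → rt
Reagents that add atoms: none
Why: DMAP-catalysed N-acylation of the oxazolidinone should load the auxiliary cleanly; no stereocentre is formed and the (R) centre of 1 is untouched.

Step 2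
Reactants: 3 (R)-4-benzyl-3-(3-methylbutanoyl)oxazolidin-2-one; 4 acrolein
Product: 6 (R)-4-benzyl-3-[(2R,3S)-3-hydroxy-2-(propan-2-yl)pent-4-enoyl]oxazolidin-2-one, via boron Z-enolate 5 (not isolated)
Conditions: Bu2BOTf, iPr2NEt, CH2Cl2, −78 → 0 °C; 4, −78 → 0 °C; pH 7 buffer, MeOH, 30% H2O2, 0 °C
Reagents that add atoms: none
Why: Evans syn-aldol reaction: the Z boron enolate reacts through a Zimmerman–Traxler chair whose face is fixed by the benzyl group of the (R)-auxiliary, which should set C7 (2R) and C6 (3S) together.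

Step 3
Reactants: 6 (R)-4-benzyl-3-[(2R,3S)-3-hydroxy-2-(propan-2-yl)pent-4-enoyl]oxazolidin-2-one
Product: 7 (2R,3S)-3-hydroxy-N-methoxy-N-methyl-2-(propan-2-yl)pent-4-enamide
Conditions: MeNH(OMe)·HCl, AlMe3, CH2Cl2, −10 → 0 °C; 0.5 M aq. HCl work-up
Reagents that add atoms: N,O-dimethylhydroxylamine hydrochloride, CNOC.Cl
Why: Weinreb transamidation with the aluminium amide, directed by the C6 aluminium alkoxide, should cleave the auxiliary at the exocyclic carbonyl without epimerising C7.

Step 4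
Reactants: 7 (2R,3S)-3-hydroxy-N-methoxy-N-methyl-2-(propan-2-yl)pent-4-enamide; 8 but-3-enylmagnesium bromide
Product: 9 (3S,4R)-3-hydroxy-4-(propan-2-yl)nona-1,8-dien-5-one
Conditions: 8 (3 equiv), THF, −78 → 0 °C; aq. NH4Cl
Reagents that add atoms: none
Why: Grignard addition to a Weinreb amide should stop at the ketone because the chelated tetrahedral magnesium adduct survives until work-up, and the same chelate protects the α-centre.

Step 5
Reactants: 9 (3S,4R)-3-hydroxy-4-(propan-2-yl)nona-1,8-dien-5-one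
Product: 11 (3S,4S,5R)-4-(propan-2-yl)nona-1,8-diene-3,5-diol, via diethylboryl ether 10 (not isolated)
Conditions: Et2BOMe, THF/MeOH (4:1), −78 °C; NaBH4, −78 °C; then evaporation from MeOH (three times)
Reagents that add atoms: none
Why: Narasaka–Prasad reduction: external hydride attacks the six-membered boron chelate axially, anti to the pseudo-axial isopropyl group, so the 1,3-syn diol and hence the all-syn C6/C7/C8 triad (C8 = R) should result.

Step 6
Reactants: 11 (3S,4S,5R)-4-(propan-2-yl)nona-1,8-diene-3,5-diol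
Product: 12 (3S,4S,5R)-3,5-bis[(tert-butyldimethylsilyl)oxy]-4-(propan-2-yl)nona-1,8-diene
Conditions: TBSOTf (2.5 equiv), 2,6-lutidine, CH2Cl2, −78 → 0 °C
Reagents that add atoms: tert-butyldimethylsilyl trifluoromethanesulfonate, CC(C)(C)[Si](C)(C)OS(=O)(=O)C(F)(F)F
Why: Silylation with the silyl triflate should protect both hindered secondary hydroxyls as ethers that offer no leaving group to the later cuprate.

Step 7
Reactants: 12 (3S,4S,5R)-3,5-bis[(tert-butyldimethylsilyl)oxy]-4-(propan-2-yl)nona-1,8-diene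
Product: 14 (3S,4S,5R)-3,5-bis[(tert-butyldimethylsilyl)oxy]-4-(propan-2-yl)cyclohex-1-ene-1-carbaldehyde, via dialdehyde 13 (not isolated)
Conditions: O3, CH2Cl2, −78 °C; Me2S, −78 °C → rt; evaporate; Bn2NH·CF3CO2H (0.3 equiv), toluene, rt → 45 °C
Reagents that add atoms: ozone, [O-][O+]=O
Why: Ozonolysis of both terminal alkenes followed by amine-salt-catalysed intramolecular aldol condensation should give the six-membered enal regioselectively, because only the adduct from the C10 enamine attacking the C5 aldehyde can dehydrate; no new stereocentre is formed.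

Step 8
Reactants: 14 (3S,4S,5R)-3,5-bis[(tert-butyldimethylsilyl)oxy]-4-(propan-2-yl)cyclohex-1-ene-1-carbaldehyde; 15 isopropenylmagnesium bromide
Product: 16 {[(2R,3S,4S,5R)-3,5-bis[(tert-butyldimethylsilyl)oxy]-4-(propan-2-yl)-2-(prop-1-en-2-yl)cyclohexylidene]methoxy}trimethylsilane (E/Z mixture)
Conditions: 15 (1.5 equiv), CuBr·SMe2 (10 mol %), Me3SiCl (2 equiv), HMPA (2 equiv), THF, −78 °C; Et3N; cold aq. NaHCO3
Reagents that add atoms: chlorotrimethylsilane, C[Si](C)(C)Cl
Why: Copper-catalysed conjugate addition of the Grignard reagent with Me3SiCl trapping should deliver isopropenyl to C5 anti to the neighbouring C6 silyloxy group (trans, both equatorial) and hold the enolate as its silyl enol ether.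

Step 9
Reactants: 16 {[(2R,3S,4S,5R)-3,5-bis[(tert-butyldimethylsilyl)oxy]-4-(propan-2-yl)-2-(prop-1-en-2-yl)cyclohexylidene]methoxy}trimethylsilane
Product: 17 (1S,2R,3S,4S,5R)-3,5-bis[(tert-butyldimethylsilyl)oxy]-1-(dimethoxymethyl)-4-(propan-2-yl)-2-(prop-1-en-2-yl)cyclohexane-1-carbaldehyde
Conditions: HC(OMe)3 (1.2 equiv), Me3SiOTf (5 mol %), CH2Cl2, −78 °C; aq. NaHCO3
Reagents that add atoms: trimethyl orthoformate, COC(OC)OC
Why: Mukaiyama-type alkylation of the enol silyl ether by the Lewis-acid-activated orthoformate builds quaternary C10; the electrophile should enter equatorially and trans to the adjacent isopropenyl group, so the acetal carbon (C14) is equatorial and the original formyl group is axial and cis to isopropenyl.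

Step 10
Reactants: 17 (1S,2R,3S,4S,5R)-3,5-bis[(tert-butyldimethylsilyl)oxy]-1-(dimethoxymethyl)-4-(propan-2-yl)-2-(prop-1-en-2-yl)cyclohexane-1-carbaldehyde
Product: 18 (1R,2R,3S,4S,5R)-3,5-bis[(tert-butyldimethylsilyl)oxy]-1-(dimethoxymethyl)-1-ethenyl-4-(propan-2-yl)-2-(prop-1-en-2-yl)cyclohexane
Conditions: Ph3PCH3Br, KN(SiMe3)2, THF, 0 °C; then 17, −78 → 0 °C
Reagents that add atoms: methyltriphenylphosphonium bromide, C[P+](c1ccccc1)(c1ccccc1)c1ccccc1.[Br-]
Why: Wittig methylenation of the non-enolisable aldehyde should turn the axial formyl group into the vinyl group (C1=C2) while the acetal keeps C14 masked; the configuration at C10 is unchanged.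

Step 11
Reactants: 18 (1R,2R,3S,4S,5R)-3,5-bis[(tert-butyldimethylsilyl)oxy]-1-(dimethoxymethyl)-1-ethenyl-4-(propan-2-yl)-2-(prop-1-en-2-yl)cyclohexane
Product: 19 (1R,2R,3S,4S,5R)-1-ethenyl-3,5-dihydroxy-4-(propan-2-yl)-2-(prop-1-en-2-yl)cyclohexane-1-carbaldehyde
Conditions: 48% aq. HF, MeCN, 0 °C → rt
Reagents that add atoms: water, O
Why: Aqueous HF in acetonitrile should cleave both silyl ethers and hydrolyse the dimethyl acetal in one operation; the all-equatorial chair keeps the 1,3-related hydroxyls from closing a bridged lactol onto the aldehyde.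

Step 12
Reactants: 19 (1R,2R,3S,4S,5R)-1-ethenyl-3,5-dihydroxy-4-(propan-2-yl)-2-(prop-1-en-2-yl)cyclohexane-1-carbaldehyde
Product: 20 (1R,2R,3S,4S,5R)-3,5-bis(acetyloxy)-1-ethenyl-4-(propan-2-yl)-2-(prop-1-en-2-yl)cyclohexane-1-carbaldehyde
Conditions: Ac2O, pyridine, DMAP (cat.), CH2Cl2, 0 °C → rt
Reagents that add atoms: acetic anhydride, CC(=O)OC(C)=O
Why: DMAP-catalysed acetylation should install the two acetates of the target; the aldehyde sits on a quaternary carbon and cannot enolise.

Step 13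
Reactants: 20 (1R,2R,3S,4S,5R)-3,5-bis(acetyloxy)-1-ethenyl-4-(propan-2-yl)-2-(prop-1-en-2-yl)cyclohexane-1-carbaldehyde
Product: 22 (1E,5Z,7S,8S,9R)-7,9-bis(acetyloxy)-5-methyl-8-(propan-2-yl)cyclodeca-1,5-diene-1-carbaldehyde, via ring-trans enal 21 (not isolated)
Conditions: DABCO (0.2 equiv), BHT (1 mol %), degassed o-xylene (0.02 M), 150 °C, sealed tube
Reagents that add atoms: none
Why: A thermal [3,3]-sigmatropic (Cope) rearrangement of the 1,5-diene C2=C1–C10–C5–C4=C3 breaks C5–C10 and joins the two terminal CH2 carbons (C2–C3), and the closest known reactions are the thermal elemane–germacrane Cope equilibration and tandem Cope–Claisen sequences in which a second event drains that equilibrium. The ten-membered ring is closed suprafacially through a six-membered chair transition state cis-fused to the chair cyclohexane, i.e. by ring expansion and not by end-to-end cyclisation, so high dilution is not needed. No sp3 stereocentre is created (C5 and C10 become sp2, C6–C8 are spectators); in the only low-energy chair of 20 (both OAc, iPr, isopropenyl and CHO equatorial, vinyl axial) C6 is pseudo-axial on the Cope chair, which should give C4=C5 as Z, and C9 is pseudo-equatorial, which gives C1=C10 first as the strained ring-trans enal 21. DABCO should then isomerise 21 by reversible conjugate addition–elimination, and as proton shuttle for the dienol that forms by 1,5-hydrogen shift from C2, to the enal 22 with the formyl group trans to C2, which is both the tiglaldehyde-type geometry and the cis-cycloalkene. The driving force is conjugation of C1=C10 with the formyl group, two trisubstituted alkenes in place of a vinyl and an isopropenyl group, and loss of the axial vinyl group on the quaternary carbon; 22 should not revert because a cis,cis-cyclodeca-1,5-diene can re-enter the Cope manifold only through a boat transition state. The step needs the cis-dialkenyl arrangement with isopropenyl equatorial (secured in steps 8 and 9) and isomerisation of the enal without touching the isolated 4Z alkene (secured by a nucleophilic, non-radical catalyst with BHT present).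

Step 14
Reactants: 22 (1E,5Z,7S,8S,9R)-7,9-bis(acetyloxy)-5-methyl-8-(propan-2-yl)cyclodeca-1,5-diene-1-carbaldehyde
Product: 23 (1S,2S,3R,5E,9Z)-5-(hydroxymethyl)-9-methyl-2-(propan-2-yl)cyclodeca-5,9-diene-1,3-diyl diacetate
Conditions: NaBH4, CeCl3·7H2O, MeOH, −40 °C
Reagents that add atoms: none
Why: Luche 1,2-reduction of the enal should give the 2,3-disubstituted E-allylic alcohol needed for reagent-controlled epoxidation, with the acetates untouched at low temperature.

Step 15
Reactants: 23 (1S,2S,3R,5E,9Z)-5-(hydroxymethyl)-9-methyl-2-(propan-2-yl)cyclodeca-5,9-diene-1,3-diyl diacetate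
Product: 24 (1R,3R,4S,5S,6Z,10R)-1-(hydroxymethyl)-7-methyl-4-(propan-2-yl)-11-oxabicyclo[8.1.0]undec-6-ene-3,5-diyl diacetate
Conditions: Ti(OiPr)4 (10 mol %), D-(−)-diethyl tartrate (12 mol %), t-BuOOH (decane, 2 equiv), 4 Å molecular sieves, CH2Cl2, −20 °C
Reagents that add atoms: tert-butyl hydroperoxide, CC(C)(C)OO
Why: Katsuki–Sharpless asymmetric epoxidation: the titanium tartrate complex delivers oxygen syn across C1=C10 on the face dictated by D-(−)-diethyl tartrate (the face opposite to the one that gives 2S,3S-epoxygeraniol with the L-(+)-ester), which should set both epoxide centres, and the isolated C4=C5 alkene does not react.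

Step 16
Reactants: 24 (1R,3R,4S,5S,6Z,10R)-1-(hydroxymethyl)-7-methyl-4-(propan-2-yl)-11-oxabicyclo[8.1.0]undec-6-ene-3,5-diyl diacetate
Product: 25 (1S,3R,4S,5S,6Z,10R)-1-formyl-7-methyl-4-(propan-2-yl)-11-oxabicyclo[8.1.0]undec-6-ene-3,5-diyl diacetate
Conditions: Dess–Martin periodinane, NaHCO3, CH2Cl2, 0 °C → rt
Reagents that add atoms: none
Why: Dess–Martin oxidation of the primary epoxy alcohol under buffered conditions should give the epoxy aldehyde without touching the epoxide, the acetates or the alkene (the C10 descriptor changes from R to S only because of priorities).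

**Compound list**

1 | (R)-4-benzyloxazolidin-2-one | O=C1N[C@H](Cc2ccccc2)CO1 | starting material
2 | 3-methylbutanoyl chloride | CC(C)CC(=O)Cl | starting material
3 | (R)-4-benzyl-3-(3-methylbutanoyl)oxazolidin-2-one | CC(C)CC(=O)N1[C@H](Cc2ccccc2)COC1=O | intermediate
4 | acrolein (prop-2-enal) | C=CC=O | starting material
5 | (R)-4-benzyl-3-[(Z)-1-[(dibutylboranyl)oxy]-3-methylbut-1-enyl]oxazolidin-2-one | CCCCB(CCCC)O/C(=C\C(C)C)N1[C@H](Cc2ccccc2)COC1=O | intermediate
6 | (R)-4-benzyl-3-[(2R,3S)-3-hydroxy-2-(propan-2-yl)pent-4-enoyl]oxazolidin-2-one | C=C[C@H](O)[C@@H](C(C)C)C(=O)N1[C@H](Cc2ccccc2)COC1=O | intermediate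
7 | (2R,3S)-3-hydroxy-N-methoxy-N-methyl-2-(propan-2-yl)pent-4-enamide | C=C[C@H](O)[C@@H](C(C)C)C(=O)N(C)OC | intermediate
8 | but-3-enylmagnesium bromide | C=CCC[Mg]Br | starting material
9 | (3S,4R)-3-hydroxy-4-(propan-2-yl)nona-1,8-dien-5-one | C=C[C@H](O)[C@@H](C(C)C)C(=O)CCC=C | intermediate
10 | (3S,4R)-3-[(diethylboranyl)oxy]-4-(propan-2-yl)nona-1,8-dien-5-one | C=C[C@H](OB(CC)CC)[C@@H](C(C)C)C(=O)CCC=C | intermediate
11 | (3S,4S,5R)-4-(propan-2-yl)nona-1,8-diene-3,5-diol | C=C[C@H](O)[C@@H](C(C)C)[C@H](O)CCC=C | intermediate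
12 | (3S,4S,5R)-3,5-bis[(tert-butyldimethylsilyl)oxy]-4-(propan-2-yl)nona-1,8-diene | C=C[C@H](O[Si](C)(C)C(C)(C)C)[C@@H](C(C)C)[C@H](O[Si](C)(C)C(C)(C)C)CCC=C | intermediate
13 | (2R,3S,4R)-2,4-bis[(tert-butyldimethylsilyl)oxy]-3-(propan-2-yl)heptanedial | O=C[C@H](O[Si](C)(C)C(C)(C)C)[C@@H](C(C)C)[C@H](O[Si](C)(C)C(C)(C)C)CCC=O | intermediate
14 | (3S,4S,5R)-3,5-bis[(tert-butyldimethylsilyl)oxy]-4-(propan-2-yl)cyclohex-1-ene-1-carbaldehyde | O=CC1=C[C@H](O[Si](C)(C)C(C)(C)C)[C@@H](C(C)C)[C@H](O[Si](C)(C)C(C)(C)C)C1 | intermediate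
15 | isopropenylmagnesium bromide (prop-1-en-2-ylmagnesium bromide) | C=C(C)[Mg]Br | starting material
16 | {[(2R,3S,4S,5R)-3,5-bis[(tert-butyldimethylsilyl)oxy]-4-(propan-2-yl)-2-(prop-1-en-2-yl)cyclohexylidene]methoxy}trimethylsilane (E/Z mixture) | C[Si](C)(C)OC=C1[C@@H](C(C)=C)[C@H](O[Si](C)(C)C(C)(C)C)[C@@H](C(C)C)[C@H](O[Si](C)(C)C(C)(C)C)C1 | intermediate
17 | (1S,2R,3S,4S,5R)-3,5-bis[(tert-butyldimethylsilyl)oxy]-1-(dimethoxymethyl)-4-(propan-2-yl)-2-(prop-1-en-2-yl)cyclohexane-1-carbaldehyde | O=C[C@@]1(C(OC)OC)[C@@H](C(C)=C)[C@H](O[Si](C)(C)C(C)(C)C)[C@@H](C(C)C)[C@H](O[Si](C)(C)C(C)(C)C)C1 | intermediate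
18 | (1R,2R,3S,4S,5R)-3,5-bis[(tert-butyldimethylsilyl)oxy]-1-(dimethoxymethyl)-1-ethenyl-4-(propan-2-yl)-2-(prop-1-en-2-yl)cyclohexane | C=C[C@@]1(C(OC)OC)[C@@H](C(C)=C)[C@H](O[Si](C)(C)C(C)(C)C)[C@@H](C(C)C)[C@H](O[Si](C)(C)C(C)(C)C)C1 | intermediate
19 | (1R,2R,3S,4S,5R)-1-ethenyl-3,5-dihydroxy-4-(propan-2-yl)-2-(prop-1-en-2-yl)cyclohexane-1-carbaldehyde | O=C[C@]1(C=C)[C@@H](C(C)=C)[C@H](O)[C@@H](C(C)C)[C@H](O)C1 | intermediate
20 | (1R,2R,3S,4S,5R)-3,5-bis(acetyloxy)-1-ethenyl-4-(propan-2-yl)-2-(prop-1-en-2-yl)cyclohexane-1-carbaldehyde | O=C[C@]1(C=C)[C@@H](C(C)=C)[C@H](OC(C)=O)[C@@H](C(C)C)[C@H](OC(C)=O)C1 | intermediate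
21 | (1Z,5Z,7S,8S,9R)-7,9-bis(acetyloxy)-5-methyl-8-(propan-2-yl)cyclodeca-1,5-diene-1-carbaldehyde | CC(=O)O[C@H]1/C=C(/C)CC/C=C(\C=O)C[C@@H](OC(C)=O)[C@@H]1C(C)C | intermediate
22 | (1E,5Z,7S,8S,9R)-7,9-bis(acetyloxy)-5-methyl-8-(propan-2-yl)cyclodeca-1,5-diene-1-carbaldehyde | CC(=O)O[C@H]1/C=C(/C)CC/C=C(/C=O)C[C@@H](OC(C)=O)[C@@H]1C(C)C | intermediate
23 | (1S,2S,3R,5E,9Z)-5-(hydroxymethyl)-9-methyl-2-(propan-2-yl)cyclodeca-5,9-diene-1,3-diyl diacetate | CC(=O)O[C@H]1/C=C(/C)CC/C=C(/CO)C[C@@H](OC(C)=O)[C@@H]1C(C)C | intermediate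
24 | (1R,3R,4S,5S,6Z,10R)-1-(hydroxymethyl)-7-methyl-4-(propan-2-yl)-11-oxabicyclo[8.1.0]undec-6-ene-3,5-diyl diacetate | CC(=O)O[C@H]1/C=C(/C)CC[C@H]2O[C@@]2(CO)C[C@@H](OC(C)=O)[C@@H]1C(C)C | intermediate
25 | (1S,3R,4S,5S,6Z,10R)-1-formyl-7-methyl-4-(propan-2-yl)-11-oxabicyclo[8.1.0]undec-6-ene-3,5-diyl diacetate | CC(=O)O[C@H]1/C=C(/C)CC[C@H]2O[C@@]2(C=O)C[C@@H](OC(C)=O)[C@@H]1C(C)C | target

**Totals**

Total step count: 16. Longest linear sequence: 16 steps (fully linear, 1 + 2 → 25).

**Steps most likely to fail**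

Step 13. The first Cope equilibrium may lie on the cyclohexane side while the geometric isomerisation that drains it is too slow, so conversion stalls. The formyl group may also cyclise thermally onto the isopropenyl group (carbonyl-ene) before rearrangement. Fallback (stoichiometric trapping instead of catalytic isomerisation): the route sets out again from 20, which is heated with PhSH (1.5 equiv) and Et3N (0.2 equiv) in degassed toluene at 120 °C with BHT. The transient enal 21 should then be removed by conjugate addition as (5Z,7S,8S,9R)-7,9-bis(acetyloxy)-5-methyl-2-(phenylsulfanyl)-8-(propan-2-yl)cyclodec-5-ene-1-carbaldehyde F1, which is no longer a 1,5-diene and cannot return. Oxidation with NaIO4 (MeOH/H2O, 0 °C), which leaves the alkene alone, should give the sulfoxide (5Z,7S,8S,9R)-7,9-bis(acetyloxy)-2-(benzenesulfinyl)-5-methyl-8-(propan-2-yl)cyclodec-5-ene-1-carbaldehyde F2. Warming F2 in toluene over CaCO3 (80 °C) should cause syn-elimination toward the acidic C10–H; because C10 can epimerise, both diastereomers should funnel to the more stable enal. The fallback returns to the route at 22.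

Step 9. Facial selectivity in the alkylation at the quaternary carbon may be poor or reversed (electrophile entering axially, cis to isopropenyl). Fallback (the two formyl equivalents are told apart chemically instead of by face): from 16 the other epimer, (1R,2R,3S,4S,5R)-3,5-bis[(tert-butyldimethylsilyl)oxy]-1-(dimethoxymethyl)-4-(propan-2-yl)-2-(prop-1-en-2-yl)cyclohexane-1-carbaldehyde F3, is separated. Its free aldehyde, now trans to isopropenyl, is reduced (NaBH4, MeOH, 0 °C) to [(1R,2R,3S,4S,5R)-3,5-bis[(tert-butyldimethylsilyl)oxy]-1-(dimethoxymethyl)-4-(propan-2-yl)-2-(prop-1-en-2-yl)cyclohexyl]methanol F4. The acetal, cis to isopropenyl, is hydrolysed (PPTS, acetone/H2O, 50 °C) to (1R,2R,3S,4S,5R)-3,5-bis[(tert-butyldimethylsilyl)oxy]-1-(hydroxymethyl)-4-(propan-2-yl)-2-(prop-1-en-2-yl)cyclohexane-1-carbaldehyde F5. Wittig methylenation with excess Ph3P=CH2 should give [(1R,2R,3S,4S,5R)-3,5-bis[(tert-butyldimethylsilyl)oxy]-1-ethenyl-4-(propan-2-yl)-2-(prop-1-en-2-yl)cyclohexyl]methanol F6. Dess–Martin oxidation then gives (1R,2R,3S,4S,5R)-3,5-bis[(tert-butyldimethylsilyl)oxy]-1-ethenyl-4-(propan-2-yl)-2-(prop-1-en-2-yl)cyclohexane-1-carbaldehyde F7, the bis-silyl ether of 19, and 48% aq. HF in MeCN returns the material to the route at 19. Both epimers of step 9 can therefore be used.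

Step 15. The chiral centres of the ring may be mismatched with the tartrate, the hindered medium-ring allylic alcohol may bind poorly to titanium, or the Lewis acid may open the new epoxide by transannular attack of the C4=C5 alkene. Fallback (iminium catalysis on the aldehyde instead of titanium catalysis on the alcohol): steps 14–16 are left out. From 22 the enal is epoxidised directly with 50% aq. H2O2 in dioxane at 35 °C, using 10 mol % of a 9-amino-9-deoxy-epi-cinchona alkaloid bis(trifluoroacetate), the known reagent-controlled epoxidation of α-branched enals. The quinine- or quinidine-derived pseudo-enantiomer is chosen for the (1R,10S) epoxide. The fallback arrives at 25 and makes no new compound (F0).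

**Further compounds**

F1 | step 13 | (5Z,7S,8S,9R)-7,9-bis(acetyloxy)-5-methyl-2-(phenylsulfanyl)-8-(propan-2-yl)cyclodec-5-ene-1-carbaldehyde (mixture at C1 and C2) | CC(=O)O[C@H]1/C=C(/C)CCC(Sc2ccccc2)C(C=O)C[C@@H](OC(C)=O)[C@@H]1C(C)C
F2 | step 13 | (5Z,7S,8S,9R)-7,9-bis(acetyloxy)-2-(benzenesulfinyl)-5-methyl-8-(propan-2-yl)cyclodec-5-ene-1-carbaldehyde (mixture at C1, C2 and S) | CC(=O)O[C@H]1/C=C(/C)CCC(S(=O)c2ccccc2)C(C=O)C[C@@H](OC(C)=O)[C@@H]1C(C)C
F3 | step 9 | (1R,2R,3S,4S,5R)-3,5-bis[(tert-butyldimethylsilyl)oxy]-1-(dimethoxymethyl)-4-(propan-2-yl)-2-(prop-1-en-2-yl)cyclohexane-1-carbaldehyde | O=C[C@]1(C(OC)OC)[C@@H](C(C)=C)[C@H](O[Si](C)(C)C(C)(C)C)[C@@H](C(C)C)[C@H](O[Si](C)(C)C(C)(C)C)C1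
F4 | step 9 | [(1R,2R,3S,4S,5R)-3,5-bis[(tert-butyldimethylsilyl)oxy]-1-(dimethoxymethyl)-4-(propan-2-yl)-2-(prop-1-en-2-yl)cyclohexyl]methanol | OC[C@]1(C(OC)OC)[C@@H](C(C)=C)[C@H](O[Si](C)(C)C(C)(C)C)[C@@H](C(C)C)[C@H](O[Si](C)(C)C(C)(C)C)C1
F5 | step 9 | (1R,2R,3S,4S,5R)-3,5-bis[(tert-butyldimethylsilyl)oxy]-1-(hydroxymethyl)-4-(propan-2-yl)-2-(prop-1-en-2-yl)cyclohexane-1-carbaldehyde | OC[C@]1(C=O)[C@@H](C(C)=C)[C@H](O[Si](C)(C)C(C)(C)C)[C@@H](C(C)C)[C@H](O[Si](C)(C)C(C)(C)C)C1
F6 | step 9 | [(1R,2R,3S,4S,5R)-3,5-bis[(tert-butyldimethylsilyl)oxy]-1-ethenyl-4-(propan-2-yl)-2-(prop-1-en-2-yl)cyclohexyl]methanol | OC[C@]1(C=C)[C@@H](C(C)=C)[C@H](O[Si](C)(C)C(C)(C)C)[C@@H](C(C)C)[C@H](O[Si](C)(C)C(C)(C)C)C1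
F7 | step 9 | (1R,2R,3S,4S,5R)-3,5-bis[(tert-butyldimethylsilyl)oxy]-1-ethenyl-4-(propan-2-yl)-2-(prop-1-en-2-yl)cyclohexane-1-carbaldehyde | O=C[C@]1(C=C)[C@@H](C(C)=C)[C@H](O[Si](C)(C)C(C)(C)C)[C@@H](C(C)C)[C@H](O[Si](C)(C)C(C)(C)C)C1
F0 | step 15 | none | none
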